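## Structural features

The target is a daucane (carotane) sesquiterpenoid ester: ring A (cyclopentane, C1–C5) and ring B (cycloheptane, C1, C5–C10) are fused trans through the C1–C5 bond. Daucane locants are used throughout: C1 is the quaternary ring-fusion carbon with a methyl, C4 the carbinol carbon with the isopropyl group, C5 the ring-fusion CH, C6 the acyloxy carbon, C7 and C10 methylenes, C8 the methyl carbinol and C9 the secondary carbinol. There are six stereocentres, (1R,4R,5S,6S,8R,9S); C4, C5, C1 and C6 are contiguous around the ring fusion, C1 is an all-carbon quaternary centre, and C4 and C8 are fully substituted carbinols. The C1 methyl, the C4 hydroxyl and the C8 methyl lie on one face (β); H5, the isopropyl group and all three ring-B oxygens (O6, O8, O9) lie on the other (α), so O6/O9 are 1,4-cis and O8/O9 form a cis-vicinal diol. Fragile elements are the phenolic aryl ester (hydride, strong base, nucleophiles) and the two tertiary alcohols (dehydration in strong acid), and only O6 of four hydroxyls is to be acylated. The real difficulty is ring B, substituted at five of its seven carbons, together with the quaternary C1 next to the C5 methine in a trans relationship. The feature exploited is that C1, C6, C7, C8, C9, C10 and the C8 methyl form the carbon pattern of a para-tolyl ring (methyl para to C1), with C5 as one extra carbon inserted between C1 and C6 and C4 as a carbonyl on that carbon. Read this way, ring B is a ring-expanded toluene, C1 becomes the β-carbon of a C4 enone, and C6–C9 a 1,3-diene, exactly where the methyl group and the three oxygens are needed.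

## Logic of the disconnections

17 ⇒ 15. The benzyl–O bond of the phenol ether and the two acetal C–O bonds at O8/O9 are cut (protecting groups only). The reason is that the ester must be made with the phenol and the diol masked. The demand is a deprotection that spares the aryl ester and both tertiary alcohols.

15 ⇒ 13 + 14. The acyl C–O6 bond is cut. The hydride- and base-labile ester is thereby introduced as late as possible and convergently. In 13 the only acylatable hydroxyl is O6–H (O4–H is tertiary, O8/O9 are tied up), so the forward step needs only an ordinary acylation of a hindered secondary alcohol.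

13 ⇒ 12. The acetal C–O8 and C–O9 bonds are cut. O9 and O6 are both secondary and are told apart only by their relation to O8 (vicinal cis versus 1,3). The forward step must therefore form the dioxolane under thermodynamic control.

12 ⇒ 11 ⇒ 10. The C7–H bond (hydride) and then the C7–O/C8–O bonds of an epoxide are cut. This brings in the tertiary O8 syn to O6 and O9 by hydroxyl direction, and lets substitution decide the site of hydride attack. The gain is that 10 has no C8 stereocentre. The demands are syn epoxidation and opening at C7 only.

10 ⇒ 8 (through 9). The C6–O and C9–O bonds are cut together as a [4+2] addition of dioxygen across the C6=C7–C8=C9 diene. Two stereocentres, necessarily cis, come from one operation, and all ring-B oxygen is removed in the retron. The demand is addition on the α-face.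

8 ⇒ 7. The C4–isopropyl bond is cut (1,2-addition to the C4 ketone). The demand is α-face attack without enolisation of a β,γ-unsaturated ketone.

7 ⇒ 5 (through 6). The C1–CH3 bond (conjugate addition) and the C5–H bond (enolate protonation) are cut. The gain is large: 5 is flat and achiral, so every stereocentre of the target descends from one enantioface selection at C1. The demands are catalyst control at a fully substituted β-carbon and kinetic protonation anti to the new methyl.

5 ⇒ 3 (through 4): the key disconnection. The C5–C1 and C5–C6 bonds are cut: C5 is taken out of ring B, which collapses to the para-tolyl ring of 3, and ring A opens to a three-atom tether. In one sentence, the route is an intramolecular Buchner ring expansion of 3. Both rings, all twelve ring carbons, the C8 methyl and the C4 carbonyl come from a monocyclic arene. The demand is aromatic cycloaddition of the carbenoid in preference to its other pathways, and base isomerisation to the cross-conjugated trienone.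

3 ⇒ 1 (through 2). The C(=O)–CHN2 bond is cut: acylation of diazomethane by 2, which is made from 1.

## Other disconnections considered

Alternative 1: ring-closing metathesis, the first plan most chemists would draw. The cut is the C8=C9 bond of alkene A2 (the 8,9-diol then comes from dihydroxylation). The forward key step is closure of seco-diene A1 with a second-generation Grubbs catalyst to A2. The step only closes the ring: A1 must already carry the four contiguous stereocentres C1, C4, C5 and C6 on a cyclopentane that has to be assembled linearly, one centre at a time. The chosen plan reaches the complete bicyclic carbon skeleton in two steps and relays the stereocentres afterwards.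

Alternative 2: one-carbon ring expansion. The cut removes C8 from ring B, leaving trans-hydrindanone A3. The forward key step is insertion of a CH(CH3) unit (diazoethane or equivalent, Lewis acid) next to the C9 carbonyl to give A4, followed by oxygenation at C8. The two migrating carbons (C7 and C10) are both methylenes with no electronic bias, so regioisomeric insertion is expected on mechanistic grounds. A3 also needs the same four contiguous stereocentres before the key step. The Buchner expansion faces no such choice because the two ortho positions of the para-tolyl ring are equivalent.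

Alternative 3: [5+2] cycloaddition. The cuts are C1–C5 and C9–C10. The forward key step is a [Rh(CO)2Cl]2-catalysed intramolecular cycloaddition of ene–vinylcyclopropane A5 to A6. The metallacycle mechanism delivers the cis ring fusion, whereas the target is trans and C5 in A6 is not epimerisable. The new alkene also lands at C6=C7, which does not prepare the O6/O8/O9 pattern. The chosen plan leaves a diene exactly at C6–C9 and sets the trans fusion by protonation.

Key step: step 2

## Route

Step 1
Reactants: 1 3-(4-methylphenyl)propanoic acid
Product: 3 1-diazo-4-(4-methylphenyl)butan-2-one, via 3-(4-methylphenyl)propanoyl chloride 2 (not isolated)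
Conditions: (COCl)2, cat. DMF, CH2Cl2, 0 °C to rt; evaporate; CH2N2 (3 equiv), Et2O, 0 °C
Reagents that add atoms: diazomethane, C=[N+]=[N-]
Why: Acid chloride formation followed by acylation of diazomethane (the diazoketone stage of the Arndt–Eistert sequence); the excess diazomethane consumes the HCl released, so the chloromethyl ketone is avoided, and no stereocentre is involved.

Step 2
Reactants: 3 1-diazo-4-(4-methylphenyl)butan-2-one
Product: 5 6-methyl-3,4-dihydroazulen-1(2H)-one, via kinetic 8aH-trienone 4 (not isolated)
Conditions: Rh2(OAc)4 (0.5 mol%), CH2Cl2, reflux, slow addition of 3 at high dilution; then Et3N (0.2 equiv), rt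
Reagents that add atoms: none
Why: Rh2(OAc)4 converts the diazoketone into an electrophilic divalent-rhodium carbenoid, which adds across the ipso–ortho π-bond of the tethered arene to give a norcaradiene; this opens by thermally allowed disrotatory 6π electrocyclisation to cycloheptatriene 4. The closest known reaction type is exactly this one, the intramolecular Buchner reaction of 1-diazo-4-arylbutan-2-ones. Ring A closes through the carbene–C(ipso) bond as a five-membered ring, the only mode a three-atom tether allows, since insertion into the benzylic C–H bond would give a cyclobutanone; ring B arises by one-carbon expansion of the benzene ring, C5 being inserted between C1 and C6. Because the arene is para-substituted the two ortho positions are equivalent, so a single regioisomer with the methyl at C8 is expected. Triethylamine then moves the C5 hydrogen to C10 through the extended enolate and should give the conjugated isomer 5 with the fully substituted C1=C5 enone. The only stereocentre formed (C5 in 4) is erased deliberately and 5 is achiral, so no stereocontrol is needed here. What the step must place is the latent functionality: enone β-carbon at C1, diene at C6–C9, carbonyl at C4. The selectivity required is aromatic cycloaddition over carbenoid dimerisation (slow addition, dilution) and the exclusion of acid, which would aromatise 4 to a 2-tetralone.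

Step 3
Reactants: 5 6-methyl-3,4-dihydroazulen-1(2H)-one
Product: 7 (3aR,8aR)-3a,6-dimethyl-3,3a,4,8a-tetrahydroazulen-1(2H)-one, via dimethylaluminium enolate 6 (not isolated)
Conditions: Me3Al (1.5 equiv), Cu(OTf)2 (5 mol%), binaphthyl-2,2'-diyl N,N-bis(1-phenylethyl)phosphoramidite (10 mol%, antipode chosen to give the R configuration at C1), Et2O, −30 °C; then MeOH, −78 °C; cold pH 7 buffer; used without delay
Reagents that add atoms: trimethylaluminium, C[Al](C)C
Why: Proposed new method: copper-catalysed enantioselective conjugate methylation with Me3Al and a chiral phosphoramidite is established for β,β-disubstituted cyclopentenones and cyclohexenones (the closest known type) but not for a fully substituted ring-fusion enone; here Me3Al activates the carbonyl, the methylcopper species formed in situ complexes one enantiotopic face of the flat C1=C5 bond, and reductive elimination from the trivalent-copper β-adduct makes the C1–CH3 bond at the only conjugate position, because the C6–C9 diene sits on the α-carbon and is cross-conjugated. Protonation of enolate 6 at −78 °C should occur kinetically at the α-carbon C5 from the face opposite the new pseudoaxial methyl, which sets the trans ring fusion and leaves the C6=C7–C8=C9 diene out of conjugation.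

Step 4
Reactants: 7 (3aR,8aR)-3a,6-dimethyl-3,3a,4,8a-tetrahydroazulen-1(2H)-one
Product: 8 (1R,4R,5R)-dauca-6,8-dien-4-ol
Conditions: iPrMgCl, CeCl3 (anhydrous), THF, −78 °C
Reagents that add atoms: isopropylmagnesium chloride, CC(C)[Mg]Cl
Why: Organocerium 1,2-addition: the weakly basic isopropylcerium reagent adds to the hindered, easily enolised β,γ-unsaturated ketone without epimerising C5 or moving the diene into conjugation. Attack should come on the α-face, syn to H5 and away from the pseudoaxial C1 methyl and the C5–C6 bond that crowd the β-face, so the hydroxyl ends cis to the C1 methyl (4R).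

Step 5
Reactants: 8 (1R,4R,5R)-dauca-6,8-dien-4-ol
Product: 10 (1R,4R,5S,6S,9S)-dauc-7-ene-4,6,9-triol, via endoperoxide 9 (not isolated)
Conditions: O2, visible light, tetraphenylporphyrin (cat.), CH2Cl2, −20 °C; then thiourea, MeOH, rt
Reagents that add atoms: dioxygen, O=O
Why: Photosensitised [4+2] cycloaddition of singlet oxygen to the s-cis cyclohepta-1,3-diene, then reduction of the O–O bond by thiourea, which leaves the new C7=C8 bond untouched. In the trans-fused ring the C1 methyl stands as a flagpole over the β-face of the diene, so dioxygen should add on the α-face (that of H5), setting C6 and C9 together and necessarily cis.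

Step 6
Reactants: 10 (1R,4R,5S,6S,9S)-dauc-7-ene-4,6,9-triol
Product: 11 (1R,4R,5S,6R,7R,8S,9S)-7,8-epoxydaucane-4,6,9-triol
Conditions: VO(acac)2 (5 mol%), tBuOOH, CH2Cl2, 0 °C to rt
Reagents that add atoms: tert-butyl hydroperoxide, CC(C)(C)OO
Why: Hydroxyl-directed epoxidation by the pentavalent vanadium alkylperoxide formed from VO(acac)2 and tBuOOH: both allylic hydroxyls (O6, O9) are on the α-face and deliver the oxidant syn, which fixes C8 with its oxygen α; the remote tertiary alcohol does not interfere.

Step 7
Reactants: 11 (1R,4R,5S,6R,7R,8S,9S)-7,8-epoxydaucane-4,6,9-triol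
Product: 12 (1R,4R,5S,6S,8R,9S)-daucane-4,6,8,9-tetrol
Conditions: LiAlH4 (excess), THF, 0 °C to reflux; H2O, then aqueous potassium sodium tartrate
Reagents that add atoms: none
Why: SN2 hydride opening of the trisubstituted epoxide at its less substituted carbon C7, anti to the epoxide oxygen, so the C8–O bond and its configuration are kept and C7 becomes the methylene. Both alkoxides are syn to the epoxide, so a Payne rearrangement is geometrically impossible.

Step 8
Reactants: 12 (1R,4R,5S,6S,8R,9S)-daucane-4,6,8,9-tetrol
Product: 13 (1R,4R,5S,6S,8R,9S)-8,9-O-isopropylidenedaucane-4,6,8,9-tetrol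
Conditions: 2,2-dimethoxypropane, PPTS (cat.), acetone, rt
Reagents that add atoms: 2,2-dimethoxypropane, COC(C)(C)OC
Why: Acid-catalysed transketalisation under thermodynamic control: the cis-vicinal O8/O9 pair closes a cis-fused dioxolane, favoured over a bridged 1,3-dioxane across O6/O8, and the O4/O6 pair points to opposite faces and cannot be bridged. This leaves O6–H as the only free hydroxyl that is not tertiary.

Step 9
Reactants: 13 (1R,4R,5S,6S,8R,9S)-8,9-O-isopropylidenedaucane-4,6,8,9-tetrol; 14 4-(benzyloxy)benzoyl chloride
Product: 15 (1R,4R,5S,6S,8R,9S)-4-hydroxy-8,9-(isopropylidenedioxy)daucan-6-yl 4-(benzyloxy)benzoate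
Conditions: Et3N, DMAP (0.2 equiv), CH2Cl2, rt to 40 °C
Reagents that add atoms: none
Why: DMAP-catalysed acylation (acylpyridinium transfer) of the single secondary hydroxyl; the tertiary C4 hydroxyl is inert under these conditions and no stereocentre is touched.

Step 10
Reactants: 15 (1R,4R,5S,6S,8R,9S)-4-hydroxy-8,9-(isopropylidenedioxy)daucan-6-yl 4-(benzyloxy)benzoate
Product: 17 (1R,4R,5S,6S,8R,9S)-4,8,9-trihydroxydaucan-6-yl 4-hydroxybenzoate, via phenol acetonide 16 (not isolated)
Conditions: H2 (1 atm), Pd/C, EtOAc–MeOH, rt; filter; then AcOH–H2O (4:1), 40 °C
Reagents that add atoms: none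
Why: Hydrogenolysis of the benzyl aryl ether (no alkene remains in the molecule) followed by mild aqueous-acid hydrolysis of the dioxolane; neither condition should cleave the aryl ester or dehydrate the tertiary alcohols, and no stereocentre is affected.

## Compound list

1 | 3-(4-methylphenyl)propanoic acid | Cc1ccc(CCC(=O)O)cc1 | starting material
2 | 3-(4-methylphenyl)propanoyl chloride | Cc1ccc(CCC(=O)Cl)cc1 | intermediate
3 | 1-diazo-4-(4-methylphenyl)butan-2-one | Cc1ccc(CCC(=O)C=[N+]=[N-])cc1 | intermediate
4 | 6-methyl-3,8a-dihydroazulen-1(2H)-one (racemic kinetic Buchner product) | O=C1CCC2=CC=C(C)C=CC12 | intermediate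
5 | 6-methyl-3,4-dihydroazulen-1(2H)-one (achiral; daucane C4=O, C1=C5, C6=C7, C8=C9) | O=C1CCC2=C1C=CC(C)=CC2 | intermediate
6 | dimethylaluminium (R)-3a,6-dimethyl-2,3,3a,4-tetrahydroazulen-1-olate | C[Al](C)OC1=C2C=CC(C)=CC[C@@]2(C)CC1 | intermediate
7 | (3aR,8aR)-3a,6-dimethyl-3,3a,4,8a-tetrahydroazulen-1(2H)-one (trans ring fusion) | O=C1CC[C@]2(C)CC=C(C)C=C[C@H]21 | intermediate
8 | (1R,4R,5R)-dauca-6,8-dien-4-ol, i.e. (1R,3aR,8aR)-3a,6-dimethyl-1-(propan-2-yl)-1,2,3,3a,4,8a-hexahydroazulen-1-ol | CC(C)[C@]1(O)CC[C@]2(C)CC=C(C)C=C[C@H]21 | intermediate
9 | (1R,4R,5S,6S,9S)-6,9-epidioxydauc-7-en-4-ol (6α,9α-endoperoxide) | CC(C)[C@]1(O)CC[C@]2(C)C[C@H](OO3)C(C)=C[C@H]3[C@H]21 | intermediate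
10 | (1R,4R,5S,6S,9S)-dauc-7-ene-4,6,9-triol | CC(C)[C@]1(O)CC[C@]2(C)C[C@H](O)C(C)=C[C@H](O)[C@H]21 | intermediate
11 | (1R,4R,5S,6R,7R,8S,9S)-7,8-epoxydaucane-4,6,9-triol (7α,8α-epoxide) | CC(C)[C@]1(O)CC[C@]2(C)C[C@H](O)[C@]3(C)O[C@@H]3[C@H](O)[C@H]21 | intermediate
12 | (1R,4R,5S,6S,8R,9S)-daucane-4,6,8,9-tetrol | CC(C)[C@]1(O)CC[C@]2(C)C[C@H](O)[C@](C)(O)C[C@H](O)[C@H]21 | intermediate
13 | (1R,4R,5S,6S,8R,9S)-8,9-O-isopropylidenedaucane-4,6,8,9-tetrol | CC(C)[C@]1(O)CC[C@]2(C)C[C@H](OC(C)(C)O3)[C@@]3(C)C[C@H](O)[C@H]21 | intermediate
14 | 4-(benzyloxy)benzoyl chloride | O=C(Cl)c1ccc(OCc2ccccc2)cc1 | starting material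
15 | (1R,4R,5S,6S,8R,9S)-4-hydroxy-8,9-(isopropylidenedioxy)daucan-6-yl 4-(benzyloxy)benzoate | CC(C)[C@]1(O)CC[C@]2(C)C[C@H](OC(C)(C)O3)[C@@]3(C)C[C@H](OC(=O)c4ccc(OCc5ccccc5)cc4)[C@H]21 | intermediate
16 | (1R,4R,5S,6S,8R,9S)-4-hydroxy-8,9-(isopropylidenedioxy)daucan-6-yl 4-hydroxybenzoate | CC(C)[C@]1(O)CC[C@]2(C)C[C@H](OC(C)(C)O3)[C@@]3(C)C[C@H](OC(=O)c4ccc(O)cc4)[C@H]21 | intermediate
17 | (1R,4R,5S,6S,8R,9S)-4,8,9-trihydroxydaucan-6-yl 4-hydroxybenzoate, i.e. (3R,3aS,4S,6R,7S,8aR)-3,6,7-trihydroxy-6,8a-dimethyl-3-(propan-2-yl)decahydroazulen-4-yl 4-hydroxybenzoate | CC(C)[C@]1(O)CC[C@]2(C)C[C@H](O)[C@](C)(O)C[C@H](OC(=O)c3ccc(O)cc3)[C@H]21 | target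

## Totals and least certain steps

Total step count: 10. Longest linear sequence: 10 steps (1 to 17); 14 is purchased.

Risk at step 3 (bears the label): The most likely failures are slow methyl transfer and weak enantioface discrimination, because the β-carbon is fully substituted and the two flanking groups of the flat enone differ only modestly. Protonation of 6 on the wrong face, or drift of the diene into conjugation during work-up, are secondary risks. Which ligand antipode delivers the methyl to the required face has to be established on the first runs. The fallback uses known chemistry, sets out from 5 and comes back to the route at 8. A stoichiometric methylcopper–boron trifluoride reagent (MeLi, CuBr·SMe2, BF3·OEt2, Et2O, −78 °C), a reagent type established for fully substituted enones, followed by the same cold protonation, should give 7 as a racemate, that is together with its mirror image (3aS,8aS)-3a,6-dimethyl-3,3a,4,8a-tetrahydroazulen-1(2H)-one F1. Organocerium addition as in step 4 should then give 8 together with its mirror image (1S,3aS,8aS)-3a,6-dimethyl-1-(propan-2-yl)-1,2,3,3a,4,8a-hexahydroazulen-1-ol F2. The two enantiomers are separated by preparative chromatography on a polysaccharide chiral stationary phase, and the route continues from 8.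

Risk at step 2 (key step): The most likely failures are carbenoid dimerisation, acid-promoted aromatisation of the norcaradiene and cycloheptatriene to a 2-tetralone, or equilibration to a double-bond isomer other than 5 during the base treatment. The fallback sets out from 1 and comes back at 5; it replaces arene cyclopropanation by ordinary alkene cyclopropanation. Birch reduction of 1 (Li, NH3, tBuOH) should give 3-(4-methylcyclohexa-1,4-dien-1-yl)propanoic acid F3. Treatment with (COCl)2 and pyridine should give 3-(4-methylcyclohexa-1,4-dien-1-yl)propanoyl chloride F4, and diazomethane then 1-diazo-4-(4-methylcyclohexa-1,4-dien-1-yl)butan-2-one F5. Rh2(OAc)4 should cyclopropanate the tether-bearing trisubstituted alkene intramolecularly to the cyclopropyl ketone 8-methyltricyclo[4.4.0.0(1,5)]dec-8-en-4-one F6. Bromine addition to the remaining alkene should give 8,9-dibromo-8-methyltricyclo[4.4.0.0(1,5)]decan-4-one F7. Double dehydrobromination with DBU should give the norcaradiene 8-methyltricyclo[4.4.0.0(1,5)]deca-7,9-dien-4-one F8, which opens to 4 and is isomerised by the same base to 5.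

Risk at step 5: The most likely failures are addition of singlet oxygen on the β-face if the isopropyl group on the α-side of C4 outweighs the flagpole methyl, or an ene reaction at the trisubstituted C8=C9 bond leading to allylic hydroperoxides. The fallback sets out from 8 and comes back at 10; it replaces the concerted cycloaddition by two stereospecific steps and has no ene pathway.
- Epoxidation with mCPBA and NaHCO3 in CH2Cl2 at 0 °C should take place at the more electron-rich trisubstituted C8=C9 bond, from the α-face, and give (1R,4R,5R,8R,9S)-8,9-epoxydauc-6-en-4-ol F9.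
- Pd(PPh3)4 (cat.) and acetic acid in THF should then give (1R,4R,5S,6S,9S)-4,9-dihydroxydauc-7-en-6-yl acetate F10. Zerovalent palladium ionises the allylic C8–O bond with inversion, and acetate attacks the distal terminus C6 of the allyl complex with a second inversion, so O6 ends syn to O9.
- Methanolysis with K2CO3 in MeOH gives 10.

Facial control in this detour rests on the epoxidation alone, and the epoxide diastereomers, unlike endoperoxides, can be separated before the stereospecific opening.

Risk at step 7: The most likely failures are hydride opening at the wrong carbon (Lewis-acid-assisted cleavage at the tertiary C8 by aluminium alkoxides) or sluggish attack on the β-face of C7. The fallback sets out from 11 and comes back at 12. Sodium phenylselenide, made from (PhSe)2 and NaBH4 in EtOH, is a soft nucleophile free of Lewis acid. It should open the epoxide at the less substituted C7 with inversion and give (1R,4R,5S,6R,7S,8S,9S)-7-(phenylselanyl)daucane-4,6,8,9-tetrol F11. Radical cleavage of the C–Se bond (Bu3SnH, AIBN, toluene, 80 °C) then gives 12 with the C8 configuration untouched.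

## Further compounds

F1 | step 3 | (3aS,8aS)-3a,6-dimethyl-3,3a,4,8a-tetrahydroazulen-1(2H)-one | O=C1CC[C@@]2(C)CC=C(C)C=C[C@@H]21
F2 | step 3 | (1S,3aS,8aS)-3a,6-dimethyl-1-(propan-2-yl)-1,2,3,3a,4,8a-hexahydroazulen-1-ol | CC(C)[C@@]1(O)CC[C@@]2(C)CC=C(C)C=C[C@@H]21
F3 | step 2 | 3-(4-methylcyclohexa-1,4-dien-1-yl)propanoic acid | CC1=CCC(CCC(=O)O)=CC1
F4 | step 2 | 3-(4-methylcyclohexa-1,4-dien-1-yl)propanoyl chloride | CC1=CCC(CCC(=O)Cl)=CC1
F5 | step 2 | 1-diazo-4-(4-methylcyclohexa-1,4-dien-1-yl)butan-2-one | CC1=CCC(CCC(=O)C=[N+]=[N-])=CC1
F6 | step 2 | 8-methyltricyclo[4.4.0.0(1,5)]dec-8-en-4-one | O=C1CCC23CC=C(C)CC2C13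
F7 | step 2 | 8,9-dibromo-8-methyltricyclo[4.4.0.0(1,5)]decan-4-one | O=C1CCC23CC(Br)C(C)(Br)CC2C13
F8 | step 2 | 8-methyltricyclo[4.4.0.0(1,5)]deca-7,9-dien-4-one | O=C1CCC23C=CC(C)=CC2C13
F9 | step 5 | (1R,4R,5R,8R,9S)-8,9-epoxydauc-6-en-4-ol | CC(C)[C@]1(O)CC[C@]2(C)C[C@@H]3O[C@]3(C)C=C[C@H]21
F10 | step 5 | (1R,4R,5S,6S,9S)-4,9-dihydroxydauc-7-en-6-yl acetate | CC(C)[C@]1(O)CC[C@]2(C)C[C@H](O)C(C)=C[C@H](OC(C)=O)[C@H]21
F11 | step 7 | (1R,4R,5S,6R,7S,8S,9S)-7-(phenylselanyl)daucane-4,6,8,9-tetrol | CC(C)[C@]1(O)CC[C@]2(C)C[C@H](O)[C@](C)(O)[C@@H]([Se]c3ccccc3)[C@H](O)[C@H]21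
A1 | alternative 1 | seco-diene: ring A of the target with allyl on C1 and a 1-hydroxy-3-methylbut-3-enyl chain on C5, configurations at C1, C4, C5, C6 as in the target | CC(C)[C@]1(O)CC[C@](C)(CC=C)[C@H]1[C@@H](O)CC(C)=C
A2 | alternative 1 | (1R,4R,5S,6S)-dauc-8-ene-4,6-diol | CC(C)[C@]1(O)CC[C@]2(C)CC=C(C)C[C@H](O)[C@H]21
A3 | alternative 2 | trans-fused 3,4-dihydroxy-7a-methyl-3-(propan-2-yl)octahydroinden-6-one (target skeleton lacking C8, carbonyl at C9) | CC(C)[C@]1(O)CC[C@]2(C)CC(=O)C[C@H](O)[C@H]21
A4 | alternative 2 | 4,6-dihydroxydaucan-9-one (C8 configuration open) | CC(C)[C@]1(O)CC[C@]2(C)CC(=O)C(C)C[C@H](O)[C@H]21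
A5 | alternative 3 | (E)-ene–vinylcyclopropane: 3-hydroxy-3-isopropyl-6-methylhepta-1,6-dienyl chain on a 2-methylcyclopropane | C=C(C)CC[C@@](O)(C(C)C)/C=C/C1CC1C
A6 | alternative 3 | cis-fused dauc-6-en-4-ol (C1 epimeric to the target series) | CC(C)[C@]1(O)CC[C@@]2(C)CCC(C)C=C[C@H]21
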